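**Plan**

- Retrosynthetic cuts, in order: the lactone C12–O6 bond; the C5–C6 bond of the ten-membered ring; the C8 angelate; the C7–C8 bond (2-(alkoxycarbonyl)allylation of a C8 aldehyde); the C1=C10 olefin (Horner–Wadsworth–Emmons).
- Forward: aldehyde 7 (C1–C5, C15) and phosphonate 10 (C8–C10, C14) give enoate aldehyde 14. Bromide 19 (C6, C7, C11–C13) is joined at C7–C8. Acylation, desilylation and double oxidation give open-chain dialdehyde 26. The ten-membered carbocycle is closed last at C5–C6, then acid closes the γ-lactone.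
- Feature used: on the ten-membered ring an exocyclic methylene (C4=C15) sits next to a vicinal diol (C5–OH, C6–O). This is the retron of a γ-silyloxyallylchromium adding to an aldehyde, and the 2-alkylacrolein C15=C4–C5HO generates that nucleophile reductively (CrCl2/Me3SiCl). The cis-in-ring C1=C10 enoate eases closure.
- Stereochemistry: C7 and C8 are set together in one ligand-controlled, syn-selective chromium-catalysed allylation, the only external source of chirality. C6 and C5 are relayed from them in the ring closure (Felkin–Anh face selection at C6, chair transition state for the 5,6-syn diol). The C1=C10 geometry comes from the olefination; the angelate Z olefin is bought.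

Key step: step 13

Remark: locants C1–C15 are those of the germacrane skeleton of the target (ring C1–C10, acrylate carbons C11–C13, ester carbon C14, methylene C15); the (S,S) antipode of the ligand in step 9 is assumed to deliver Si-face addition, otherwise its mirror image is used.

**Route**

Step 1
Reactants: 1 2-methylenepropane-1,3-diol; 2 tert-butyldimethylsilyl chloride
Product: 3 2-({[tert-butyl(dimethyl)silyl]oxy}methyl)prop-2-en-1-ol
Conditions: NaH (1.0 equiv), THF, 0 °C; then t-BuMe2SiCl (1.0 equiv), 0 °C to rt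
Reagents that add atoms: 2 tert-butyldimethylsilyl chloride, CC(C)(C)[Si](C)(C)Cl
Why: The sparingly soluble monosodium alkoxide of the symmetrical diol is silylated once, so the mono-silyl ether should form cleanly (Williamson-type O-silylation).

Step 2
Reactants: 3 mono-silyl ether; 4 triethyl orthoacetate
Product: 6 ethyl 4-({[tert-butyl(dimethyl)silyl]oxy}methyl)pent-4-enoate, via ketene acetal 5 (not isolated)
Conditions: MeC(OEt)3 (6 equiv), EtCO2H (0.1 equiv), 140 °C, EtOH distilled off
Reagents that add atoms: 4 triethyl orthoacetate, CC(OCC)(OCC)OCC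
Why: Johnson–Claisen rearrangement, in which acid-catalysed exchange gives ketene acetal 5 and its [3,3]-sigmatropic shift forms the C2–C3 bond and leaves the double bond as the C4=C15 methylene.

Step 3
Reactants: 6 ethyl ester
Product: 7 4-({[tert-butyl(dimethyl)silyl]oxy}methyl)pent-4-enal
Conditions: i-Bu2AlH (1.05 equiv), CH2Cl2, −78 °C; then MeOH, aq. Rochelle salt
Reagents that add atoms: none
Why: Partial ester reduction at −78 °C stops at the aluminium hemiacetal, which releases the aldehyde on work-up.

Step 4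
Reactants: 8 trimethyl phosphonoacetate; 9 2-bromo-1,1-dimethoxyethane
Product: 10 methyl 2-(dimethoxyphosphoryl)-4,4-dimethoxybutanoate (racemic)
Conditions: NaH (1.0 equiv), DMF, 0 °C; then 9 (1.2 equiv), NaI (10 mol %), 90 °C
Reagents that add atoms: none
Why: SN2 alkylation of the sodium phosphonoacetate anion by the primary bromide, helped by iodide catalysis, puts the masked C8 aldehyde on the future C10.

Step 5
Reactants: 7 aldehyde; 10 phosphonate
Product: 11 methyl (2E)-6-({[tert-butyl(dimethyl)silyl]oxy}methyl)-2-(2,2-dimethoxyethyl)hepta-2,6-dienoate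
Conditions: NaH (1.1 equiv), THF, 0 °C; then 7, 0 °C to rt
Reagents that add atoms: none
Why: Horner–Wadsworth–Emmons olefination under equilibrating sodium conditions should favour the (E)-enoate, with the ester trans to the C2 chain as the target requires; any (Z)-isomer is removed by chromatography.

Step 6
Reactants: 11 acetal; 12 water
Product: 14 methyl (2E)-6-({[tert-butyl(dimethyl)silyl]oxy}methyl)-2-(2-oxoethyl)hepta-2,6-dienoate, via pyridinium salt 13 (not isolated)
Conditions: Et3SiOTf (2 equiv), 2,4,6-collidine (3 equiv), CH2Cl2, 0 °C; then H2O, 0 °C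
Reagents that add atoms: 12 water, O
Why: The silyl triflate–collidine pair converts the dimethyl acetal into pyridinium salt 13, which water hydrolyses at near-neutral pH, so the silyl ether survives and the β,γ-unsaturated aldehyde should not move into conjugation (chemoselective acetal cleavage).

Step 7
Reactants: 15 {[tert-butyl(dimethyl)silyl]oxy}acetaldehyde; 16 tert-butyl acrylate
Product: 17 tert-butyl 4-{[tert-butyl(dimethyl)silyl]oxy}-3-hydroxy-2-methylidenebutanoate (racemic)
Conditions: DABCO (1.0 equiv), 1,4-dioxane/H2O (1:1), rt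
Reagents that add atoms: none
Why: Morita–Baylis–Hillman reaction of the activated α-oxygenated aldehyde with the acrylate; the racemic carbinol centre does not matter because it becomes sp2 in step 8.

Step 8
Reactants: 17 allylic alcohol; 18 N-bromosuccinimide
Product: 19 tert-butyl (2Z)-2-(bromomethyl)-4-{[tert-butyl(dimethyl)silyl]oxy}but-2-enoate
Conditions: NBS (1.5 equiv), Me2S (1.8 equiv), CH2Cl2, 0 °C to rt
Reagents that add atoms: 18 N-bromosuccinimide, O=C1CCC(=O)N1Br
Why: The sulfonium reagent from NBS and Me2S activates the alcohol and bromide attacks the methylene terminus (SN2′), which should give the more stable (Z)-2-(bromomethyl)alkenoate with the CH2OSi group trans to the ester.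

Step 9
Reactants: 14 aldehyde; 19 allylic bromide
Product: 21 1-tert-butyl 7-methyl (3S,4R,6E)-3-({[tert-butyl(dimethyl)silyl]oxy}methyl)-6-[4-({[tert-butyl(dimethyl)silyl]oxy}methyl)pent-4-en-1-ylidene]-4-hydroxy-2-methylideneheptanedioate, via silyl ether 20 (not isolated)
Conditions: CrCl2 (10 mol %), (S,S)-1,8-bis(4-isopropyl-4,5-dihydrooxazol-2-yl)-3,6-diphenyl-9H-carbazole (12 mol %), i-Pr2NEt (30 mol %), Mn (2 equiv), Me3SiCl (2 equiv), THF, rt; then citric acid (aq), MeOH, 0 °C
Reagents that add atoms: none
Why: Catalytic enantioselective Nozaki–Hiyama–Kishi 2-(alkoxycarbonyl)allylation, in which the allylchromium keeps the silyloxymethyl group trans to the ester and therefore axial in the chair transition state, so the 7,8-syn adduct is expected, while the chiral tridentate ligand on chromium selects the Si face of aldehyde 14 and so sets C8 (R) and with it C7; the tert-butyl ester resists lactonisation.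

Step 10
Reactants: 21 alcohol; 22 angelic acid
Product: 24 the C8 angelate of 21 (3S,4R; 4-{[(2Z)-2-methylbut-2-enoyl]oxy}), via mixed anhydride 23 (not isolated)
Conditions: 22 (3 equiv), 2,4,6-trichlorobenzoyl chloride (3 equiv), Et3N (6 equiv), toluene, rt; then 21, toluene, 80 °C
Reagents that add atoms: 22 angelic acid, C/C=C(/C)C(=O)O
Why: Yamaguchi esterification through mixed anhydride 23, run without a nucleophilic amine catalyst, should acylate the hindered C8 hydroxyl at the angeloyl carbonyl without Z-to-E isomerisation to the tiglate.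

Step 11
Reactants: 24 bis-silyl ether
Product: 25 1-tert-butyl 7-methyl (3S,4R,6E)-3-(hydroxymethyl)-6-[4-(hydroxymethyl)pent-4-en-1-ylidene]-2-methylidene-4-{[(2Z)-2-methylbut-2-enoyl]oxy}heptanedioate
Conditions: HF·pyridine, pyridine, THF, 0 °C to rt
Reagents that add atoms: none
Why: Buffered fluoride cleaves both primary silyl ethers (strong Si–F bond) and should leave the angelate, the methyl ester and the tert-butyl ester, which is too hindered to lactonise with the C6 hydroxyl.

Step 12
Reactants: 25 diol
Product: 26 1-tert-butyl 7-methyl (3R,4R,6E)-3-formyl-6-(4-formylpent-4-en-1-ylidene)-2-methylidene-4-{[(2Z)-2-methylbut-2-enoyl]oxy}heptanedioate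
Conditions: Dess–Martin periodinane (3 equiv), NaHCO3, CH2Cl2, 0 °C to rt; filtered and used crude at once
Reagents that add atoms: none
Why: Dess–Martin oxidation takes both primary alcohols to aldehydes (the allylic one to the 2-alkylacrolein) under mild buffered conditions, chosen because the C6 aldehyde has an acidic C7–H next to a β-acyloxy group.

Step 13
Reactants: 26 dialdehyde; 27 chlorotrimethylsilane
Product: 28 ten-membered ring bis(trimethylsilyl) ether: methyl (1E)-8-(3-tert-butoxy-3-oxoprop-1-en-2-yl)-5-methylidene-9-{[(2Z)-2-methylbut-2-enoyl]oxy}-6,7-bis[(trimethylsilyl)oxy]cyclodec-1-ene-1-carboxylate, (5S,6S,7R,8R) in target numbering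
Conditions: CrCl2 (8 equiv), Me3SiCl (6 equiv), DMF, rt; 26 added by syringe pump over 12 h (final 2 mM); aq. NaHCO3
Reagents that add atoms: 27 chlorotrimethylsilane, C[Si](C)(C)Cl
Why: Divalent chromium reduces only the Me3SiCl-activated enal, in two one-electron steps through a silyloxyallyl radical, to a γ-silyloxyallylchromium of trivalent chromium with the metal on C15, which adds through its oxygen-bearing γ-carbon C5 to the C6 aldehyde in a six-membered chair transition state (SE2′), so that the C5–C6 bond forms and the C4=C15 methylene is regenerated. The closest known reaction type is the CrCl2/R3SiCl pinacol-type cross-coupling of 2-alkylacroleins with aldehydes, known in intramolecular form for common rings, together with Nozaki–Hiyama–Kishi allylation closures of ten-membered germacrane rings. The ten-membered carbocycle (C1–C10) is closed in the 10-exo-trig mode on the C6 carbonyl. C5 is controlled by simple diastereoselection: as for other 2-alkylacroleins the C3 branch on C4 should turn the silyloxy group toward the CH2–Cr terminus, where it is axial in the chair while the C7 branch of the aldehyde is equatorial, which gives the 5,6-syn diol. C6 is controlled by the C7 stereocentre: Felkin–Anh addition to the Re face with the C8 branch anti to the incoming carbon and the acrylate unit gauche to the carbonyl, reinforced by the 1,3-anti relation to the C8 acyloxy group, should give the O6/C11 relationship of the trans-fused lactone. The step needs chemoselectivity (enal against saturated aldehyde, esters and enoates, secured by the easier reduction of the silyl-activated conjugated aldehyde) and ring closure over oligomerisation (secured by slow addition at high dilution and by the cis-in-ring C1=C10 enoate and three sp2 ring atoms, which relieve transannular strain).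

Step 14
Reactants: 28 bis(trimethylsilyl) ether
Product: 31 target CNP0163095.1, via diol 29 (not isolated), via hydroxy acid 30 (not isolated)
Conditions: CF3CO2H/CH2Cl2 (1:4), 0 °C to rt
Reagents that add atoms: none
Why: Acid removes both trimethylsilyl ethers and the tert-butyl ester, and γ-hydroxy acid 30 should close (5-exo-trig) on O6 to the α-methylene-γ-butyrolactone in preference to the δ-lactone on O5, leaving the C5 hydroxyl free and no stereocentre touched.

**Compound list**

1 | 2-methylenepropane-1,3-diol | C=C(CO)CO | starting material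
2 | tert-butyldimethylsilyl chloride | CC(C)(C)[Si](C)(C)Cl | starting material
3 | 2-({[tert-butyl(dimethyl)silyl]oxy}methyl)prop-2-en-1-ol | C=C(CO)CO[Si](C)(C)C(C)(C)C | intermediate
4 | triethyl orthoacetate | CC(OCC)(OCC)OCC | starting material
5 | mixed ketene acetal, the 1-ethoxyvinyl ether of 3 | C=C(OCC)OCC(=C)CO[Si](C)(C)C(C)(C)C | intermediate
6 | ethyl 4-({[tert-butyl(dimethyl)silyl]oxy}methyl)pent-4-enoate | CCOC(=O)CCC(=C)CO[Si](C)(C)C(C)(C)C | intermediate
7 | 4-({[tert-butyl(dimethyl)silyl]oxy}methyl)pent-4-enal | O=CCCC(=C)CO[Si](C)(C)C(C)(C)C | intermediate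
8 | trimethyl phosphonoacetate | COC(=O)CP(=O)(OC)OC | starting material
9 | 2-bromo-1,1-dimethoxyethane | BrCC(OC)OC | starting material
10 | methyl 2-(dimethoxyphosphoryl)-4,4-dimethoxybutanoate (racemic) | COC(=O)C(CC(OC)OC)P(=O)(OC)OC | intermediate
11 | methyl (2E)-6-({[tert-butyl(dimethyl)silyl]oxy}methyl)-2-(2,2-dimethoxyethyl)hepta-2,6-dienoate | COC(=O)/C(CC(OC)OC)=C/CCC(=C)CO[Si](C)(C)C(C)(C)C | intermediate
12 | water | O | starting material
13 | N-(1-methoxyalkyl)-2,4,6-trimethylpyridinium triflate from 11 (one methoxy group of the acetal replaced by the collidine nitrogen) | COC(C/C(C(=O)OC)=C\CCC(=C)CO[Si](C)(C)C(C)(C)C)[n+]1c(C)cc(C)cc1C.[O-]S(=O)(=O)C(F)(F)F | intermediate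
14 | methyl (2E)-6-({[tert-butyl(dimethyl)silyl]oxy}methyl)-2-(2-oxoethyl)hepta-2,6-dienoate | COC(=O)/C(CC=O)=C/CCC(=C)CO[Si](C)(C)C(C)(C)C | intermediate
15 | {[tert-butyl(dimethyl)silyl]oxy}acetaldehyde | O=CCO[Si](C)(C)C(C)(C)C | starting material
16 | tert-butyl acrylate | C=CC(=O)OC(C)(C)C | starting material
17 | tert-butyl 4-{[tert-butyl(dimethyl)silyl]oxy}-3-hydroxy-2-methylidenebutanoate (racemic) | C=C(C(O)CO[Si](C)(C)C(C)(C)C)C(=O)OC(C)(C)C | intermediate
18 | N-bromosuccinimide | O=C1CCC(=O)N1Br | starting material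
19 | tert-butyl (2Z)-2-(bromomethyl)-4-{[tert-butyl(dimethyl)silyl]oxy}but-2-enoate | BrC/C(C(=O)OC(C)(C)C)=C\CO[Si](C)(C)C(C)(C)C | intermediate
20 | O8-trimethylsilyl ether of 21 | C=C(C(=O)OC(C)(C)C)[C@@H](CO[Si](C)(C)C(C)(C)C)[C@H](O[Si](C)(C)C)C/C(C(=O)OC)=C\CCC(=C)CO[Si](C)(C)C(C)(C)C | intermediate
21 | 1-tert-butyl 7-methyl (3S,4R,6E)-3-({[tert-butyl(dimethyl)silyl]oxy}methyl)-6-[4-({[tert-butyl(dimethyl)silyl]oxy}methyl)pent-4-en-1-ylidene]-4-hydroxy-2-methylideneheptanedioate (7,8-syn; C7 S, C8 R in target numbering) | C=C(C(=O)OC(C)(C)C)[C@@H](CO[Si](C)(C)C(C)(C)C)[C@H](O)C/C(C(=O)OC)=C\CCC(=C)CO[Si](C)(C)C(C)(C)C | intermediate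
22 | angelic acid, (Z)-2-methylbut-2-enoic acid | C/C=C(/C)C(=O)O | starting material
23 | (Z)-2-methylbut-2-enoic 2,4,6-trichlorobenzoic anhydride | C/C=C(/C)C(=O)OC(=O)c1c(Cl)cc(Cl)cc1Cl | intermediate
24 | C8 angelate of 21: 1-tert-butyl 7-methyl (3S,4R,6E)-3-({[tert-butyl(dimethyl)silyl]oxy}methyl)-6-[4-({[tert-butyl(dimethyl)silyl]oxy}methyl)pent-4-en-1-ylidene]-2-methylidene-4-{[(2Z)-2-methylbut-2-enoyl]oxy}heptanedioate | C=C(C(=O)OC(C)(C)C)[C@@H](CO[Si](C)(C)C(C)(C)C)[C@H](OC(=O)/C(C)=C\C)C/C(C(=O)OC)=C\CCC(=C)CO[Si](C)(C)C(C)(C)C | intermediate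
25 | 1-tert-butyl 7-methyl (3S,4R,6E)-3-(hydroxymethyl)-6-[4-(hydroxymethyl)pent-4-en-1-ylidene]-2-methylidene-4-{[(2Z)-2-methylbut-2-enoyl]oxy}heptanedioate | C=C(C(=O)OC(C)(C)C)[C@@H](CO)[C@H](OC(=O)/C(C)=C\C)C/C(C(=O)OC)=C\CCC(=C)CO | intermediate
26 | 1-tert-butyl 7-methyl (3R,4R,6E)-3-formyl-6-(4-formylpent-4-en-1-ylidene)-2-methylidene-4-{[(2Z)-2-methylbut-2-enoyl]oxy}heptanedioate | C=C(C(=O)OC(C)(C)C)[C@@H](C=O)[C@H](OC(=O)/C(C)=C\C)C/C(C(=O)OC)=C\CCC(=C)C=O | intermediate
27 | chlorotrimethylsilane | C[Si](C)(C)Cl | starting material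
28 | methyl (1E)-8-(3-tert-butoxy-3-oxoprop-1-en-2-yl)-5-methylidene-9-{[(2Z)-2-methylbut-2-enoyl]oxy}-6,7-bis[(trimethylsilyl)oxy]cyclodec-1-ene-1-carboxylate, (5S,6S,7R,8R) in target numbering | C=C(C(=O)OC(C)(C)C)[C@@H]1[C@H](OC(=O)/C(C)=C\C)C/C(C(=O)OC)=C\CCC(=C)[C@H](O[Si](C)(C)C)[C@H]1O[Si](C)(C)C | intermediate
29 | 5,6-diol tert-butyl ester (28 without the two trimethylsilyl groups), (5S,6S,7S,8R) in target numbering | C=C(C(=O)OC(C)(C)C)[C@@H]1[C@H](OC(=O)/C(C)=C\C)C/C(C(=O)OC)=C\CCC(=C)[C@H](O)[C@H]1O | intermediate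
30 | 5,6-dihydroxy acrylic acid (29 with the tert-butyl ester cleaved) | C=C(C(=O)O)[C@@H]1[C@H](OC(=O)/C(C)=C\C)C/C(C(=O)OC)=C\CCC(=C)[C@H](O)[C@H]1O | intermediate
31 | target CNP0163095.1: methyl (1(10)E,5S,6S,7R,8R)-5-hydroxy-8-{[(2Z)-2-methylbut-2-enoyl]oxy}-12-oxo-germacra-1(10),4(15),11(13)-trien-12,6-olid-14-oate | C=C1C(=O)O[C@H]2[C@H]1[C@H](OC(=O)/C(C)=C\C)C/C(C(=O)OC)=C\CCC(=C)[C@@H]2O | target

**Step count and risks**

Total step count: 14. Longest linear sequence: 11 steps (steps 1, 2, 3, 5, 6, 9, 10, 11, 12, 13, 14).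

Step 13 (most likely to fail). In the strained ten-membered transition state the silyloxy group may sit equatorial or the aldehyde branch axial, so the ring would close with the 5,6-anti relationship (the C5 epimer), alongside oligomerisation if closure is slow. Fallback: C5 is corrected after the ring is made. Setting out from 26, the conditions of step 13 would give the C5 epimer of 28 F1. The acid treatment of step 14 would pass through the C5 epimer of 29 F2 and the C5 epimer of 30 F3 to the C5 epimer of 31 F4. Mitsunobu inversion of its single hydroxyl (HCO2H, PPh3, diisopropyl azodicarboxylate, THF, 0 °C) would give the 5-O-formate of 31 F5 with the correct C5 configuration. Mild methanolysis (KHCO3, MeOH, 0 °C) removes the formate and comes back to the route at 31.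

Step 9. Equilibration of the allylchromium geometry would erode the syn selectivity, the ligand may give poor face selection with this γ-substituted reagent, and the allylchromium may lose silanolate by 1,4-elimination to a diene. Fallback: a non-equilibrating boron reagent. Setting out from 17, acetylation (Ac2O, DMAP cat., pyridine) would give the acetate of 17 F6. Copper-catalysed SN2′ borylation (bis(pinacolato)diboron, CuCl, LiCl, KOAc, DMF, rt) would give the allylboronate F7, with the CH2OSi group cis to the CH2–B carbon. Allylboration of 14 catalysed by a chiral phosphoric acid (3,3′-bis(2,4,6-triisopropylphenyl)-1,1′-binaphthyl-2,2′-diyl hydrogen phosphate, antipode chosen for Si-face addition, toluene, −30 °C) proceeds through a closed chair that translates the olefin geometry into the syn adduct, the O-boryl adduct F8. Aqueous work-up comes back to the route at 21.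

Step 12. E1cB loss of angelic acid across C7–C8, or migration of the C11=C13 double bond into conjugation with the C6 aldehyde, may occur during oxidation, work-up or the slow addition of step 13. Fallback: the β-oxygen is carried as an ether, a far poorer leaving group, and the angelate is introduced after ring closure. Setting out from 21, 4-methoxybenzyl trichloroacetimidate with Sc(OTf)3 (cat., toluene, 0 °C) would give the O8 4-methoxybenzyl ether of 21 F9. HF·pyridine would give the diol F10, and Dess–Martin oxidation the β-alkoxy dialdehyde F11. The conditions of step 13 would give the ring-closed bis(trimethylsilyl) ether F12. DDQ (CH2Cl2, pH 7 buffer, 0 °C) would free the C8 alcohol F13. Yamaguchi angeloylation as in step 10 comes back to the route at 28.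

**Further compounds**

F1 | step 13 | C5 epimer of 28 | C=C(C(=O)OC(C)(C)C)[C@@H]1[C@H](OC(=O)/C(C)=C\C)C/C(C(=O)OC)=C\CCC(=C)[C@@H](O[Si](C)(C)C)[C@H]1O[Si](C)(C)C
F2 | step 13 | C5 epimer of 29 | C=C(C(=O)OC(C)(C)C)[C@@H]1[C@H](OC(=O)/C(C)=C\C)C/C(C(=O)OC)=C\CCC(=C)[C@@H](O)[C@H]1O
F3 | step 13 | C5 epimer of 30 | C=C(C(=O)O)[C@@H]1[C@H](OC(=O)/C(C)=C\C)C/C(C(=O)OC)=C\CCC(=C)[C@@H](O)[C@H]1O
F4 | step 13 | C5 epimer of 31 | C=C1C(=O)O[C@H]2[C@H]1[C@H](OC(=O)/C(C)=C\C)C/C(C(=O)OC)=C\CCC(=C)[C@H]2O
F5 | step 13 | 5-O-formate of 31 | C=C1C(=O)O[C@H]2[C@H]1[C@H](OC(=O)/C(C)=C\C)C/C(C(=O)OC)=C\CCC(=C)[C@@H]2OC=O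
F6 | step 9 | acetate of 17 | C=C(C(OC(C)=O)CO[Si](C)(C)C(C)(C)C)C(=O)OC(C)(C)C
F7 | step 9 | allylboronate: tert-butyl 4-{[tert-butyl(dimethyl)silyl]oxy}-2-[(4,4,5,5-tetramethyl-1,3,2-dioxaborolan-2-yl)methyl]but-2-enoate, CH2OSi cis to CH2B | CC1(C)OB(C/C(C(=O)OC(C)(C)C)=C\CO[Si](C)(C)C(C)(C)C)OC1(C)C
F8 | step 9 | O-boryl adduct, the O8 pinacolboryl ester of 21 | C=C(C(=O)OC(C)(C)C)[C@@H](CO[Si](C)(C)C(C)(C)C)[C@H](OB1OC(C)(C)C(C)(C)O1)C/C(C(=O)OC)=C\CCC(=C)CO[Si](C)(C)C(C)(C)C
F9 | step 12 | O8 4-methoxybenzyl ether of 21 | C=C(C(=O)OC(C)(C)C)[C@@H](CO[Si](C)(C)C(C)(C)C)[C@H](OCc1ccc(OC)cc1)C/C(C(=O)OC)=C\CCC(=C)CO[Si](C)(C)C(C)(C)C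
F10 | step 12 | diol, F9 without the two silyl groups | C=C(C(=O)OC(C)(C)C)[C@@H](CO)[C@H](OCc1ccc(OC)cc1)C/C(C(=O)OC)=C\CCC(=C)CO
F11 | step 12 | β-alkoxy dialdehyde, the O8 4-methoxybenzyl analogue of 26 | C=C(C(=O)OC(C)(C)C)[C@@H](C=O)[C@H](OCc1ccc(OC)cc1)C/C(C(=O)OC)=C\CCC(=C)C=O
F12 | step 12 | ring-closed bis(trimethylsilyl) ether, the O8 4-methoxybenzyl analogue of 28 | C=C(C(=O)OC(C)(C)C)[C@@H]1[C@H](OCc2ccc(OC)cc2)C/C(C(=O)OC)=C\CCC(=C)[C@H](O[Si](C)(C)C)[C@H]1O[Si](C)(C)C
F13 | step 12 | C8 alcohol, 28 without the angeloyl group | C=C(C(=O)OC(C)(C)C)[C@@H]1[C@H](O)C/C(C(=O)OC)=C\CCC(=C)[C@H](O[Si](C)(C)C)[C@H]1O[Si](C)(C)C
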